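**Retrosynthetic overview**

1. Last step: neutral hydrogenolysis of the benzyl ester and benzyl ether of the protected depside.
2. Key disconnection: the depside is cut at the aryl C–O bond, not the usual acyl C–O bond. The ring A carboxylic acid acts as an O-nucleophile toward a ring B aryl bromide in a photosensitised NiBr2/bipyridine C–O cross-coupling, so the hindered, enolisable ring A acyl group is never activated.
3. Each 2-(2-oxopentyl)benzoate unit is unmasked from a 3-propylisocoumarin by hydroxide opening (ring A as the free acid, ring B trapped as its dibenzyl derivative).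
4. Each isocoumarin comes from a commercial benzoic acid by carboxylate-directed C–H acylmethylation/annulation with one shared butanoyl sulfoxonium ylide.
5. Ring order: both benzene rings are bought. Only two pyranone rings are made (ring A isocoumarin first, ring B isocoumarin second), and both are opened again before the coupling.

Assumption: the target SMILES is achiral (no stereocentre), so "single enantiomer" needs no stereocontrol and no step creates a stereocentre.

**Route**

Step 1
Reactants: 1 trimethylsulfoxonium iodide; 2 butanoyl chloride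
Product: 4 1-(dimethyl(oxo)-λ6-sulfanylidene)pentan-2-one, via dimethylsulfoxonium methylide 3 (not isolated)
Conditions: 1 (3.0 equiv), KOtBu (3.0 equiv), THF, reflux, 2 h; then 2 (1.0 equiv), 0 °C → rt, 1 h
Reagents that add atoms: none
Why: Corey–Chaykovsky-type C-acylation of the methylide by the acid chloride, with a second equivalent of methylide removing the acidic proton to give the stabilised ylide.

Step 2
Reactants: 5 2,4-dimethoxybenzoic acid; 4 1-(dimethyl(oxo)-λ6-sulfanylidene)pentan-2-one
Product: 7 6,8-dimethoxy-3-propyl-1H-isochromen-1-one, via open keto acid 6 (not isolated)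
Conditions: [Cp*RhCl2]2 (2.5 mol %), AgSbF6 (10 mol %), NaOAc (30 mol %), 4 (1.5 equiv), HFIP, 60 °C, 12 h; then TsOH·H2O (20 mol %), 60 °C, 2 h
Reagents that add atoms: none
Why: Carboxylate-directed C–H activation by the cationic Cp*Rh catalyst (trivalent rhodium) at C6, the only free ortho position, then carbene transfer from the ylide with loss of DMSO (C–H acylmethylation) and acid-promoted cyclodehydration of the keto acid to the isocoumarin.

Step 3
Reactants: 7 6,8-dimethoxy-3-propyl-1H-isochromen-1-one
Product: 8 8-hydroxy-6-methoxy-3-propyl-1H-isochromen-1-one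
Conditions: BCl3 (1.5 equiv, 1 M in CH2Cl2), CH2Cl2, −78 → 0 °C; then H2O
Reagents that add atoms: none
Why: Chelation-controlled Lewis-acid ether cleavage, in which BCl3 bridges the lactone carbonyl and the peri C8 methoxy group so that only this ether is cleaved and the C6 methoxy group survives.

Step 4
Reactants: 8 8-hydroxy-6-methoxy-3-propyl-1H-isochromen-1-one
Product: 10 2-hydroxy-4-methoxy-6-(2-oxopentyl)benzoic acid, via dipotassium salt 9 (not isolated)
Conditions: KOH (3 equiv), THF/H2O 1:1, 40 °C, 2 h; then 1 M HCl to pH 3 at 0 °C, EtOAc extraction, concentrate cold, use at once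
Reagents that add atoms: potassium hydroxide, [K+].[OH-]
Why: Saponification of the enol lactone, where the enolate leaving group tautomerises to the ketone and the carboxylate cannot re-close, and cold acidification frees the keto acid without the heat or strong acid that cyclodehydration needs.

Step 5
Reactants: 11 4-bromo-2-methoxybenzoic acid; 4 1-(dimethyl(oxo)-λ6-sulfanylidene)pentan-2-one
Product: 13 6-bromo-8-methoxy-3-propyl-1H-isochromen-1-one, via open keto acid 12 (not isolated)
Conditions: [Cp*RhCl2]2 (2.5 mol %), AgSbF6 (10 mol %), NaOAc (30 mol %), 4 (1.5 equiv), HFIP, 60 °C, 12 h; then TsOH·H2O (20 mol %), 60 °C, 2 h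
Reagents that add atoms: none
Why: The same carboxylate-directed C–H acylmethylation/annulation at C6, the only ortho C–H, with the C–Br bond inert to the Cp*Rh catalyst.

Step 6
Reactants: 13 6-bromo-8-methoxy-3-propyl-1H-isochromen-1-one
Product: 14 6-bromo-8-hydroxy-3-propyl-1H-isochromen-1-one
Conditions: BCl3 (1.5 equiv, 1 M in CH2Cl2), CH2Cl2, −78 → 0 °C; then H2O
Reagents that add atoms: none
Why: The same chelation-controlled BCl3 demethylation of the peri methoxy group, with the aryl bromide and enol lactone untouched at low temperature.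

Step 7
Reactants: 14 6-bromo-8-hydroxy-3-propyl-1H-isochromen-1-one
Product: 16 benzyl 2-(benzyloxy)-4-bromo-6-(2-oxopentyl)benzoate, via dipotassium salt 15 (not isolated)
Conditions: KOH (2.05 equiv), THF/H2O, 40 °C, 2 h; evaporate to dryness (toluene azeotrope); then BnBr (2.3 equiv), DMF, rt, 16 h
Reagents that add atoms: potassium hydroxide, [K+].[OH-]; benzyl bromide, BrCc1ccccc1
Why: Enol-lactone saponification gives the phenoxide/carboxylate dianion, which undergoes double SN2 O-benzylation (Williamson etherification plus carboxylate alkylation) with no base stronger than the phenoxide present, so the unmasked ketone is not enolised.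

Step 8
Reactants: 10 2-hydroxy-4-methoxy-6-(2-oxopentyl)benzoic acid; 16 benzyl 2-(benzyloxy)-4-bromo-6-(2-oxopentyl)benzoate
Product: 17 benzyl 2-(benzyloxy)-4-{[2-hydroxy-4-methoxy-6-(2-oxopentyl)benzoyl]oxy}-6-(2-oxopentyl)benzoate
Conditions: 10 (1.3 equiv), t-BuNH(i-Pr) (1.3 equiv, never in excess over 10), NiBr2(dme) (5 mol %), 4,4'-di-tert-butyl-2,2'-bipyridine (5 mol %), Ir(ppy)3 (1 mol %), DMF, blue LEDs (450 nm), 25 °C, 24 h
Reagents that add atoms: none
Why: Photosensitised nickel-catalysed C(aryl)–O cross-coupling of a carboxylic acid with an aryl bromide (oxidative addition of the unhindered, ester-activated C–Br bond to zerovalent nickel, bromide/carboxylate exchange, then C–O reductive elimination triggered by triplet energy transfer from excited Ir(ppy)3), in which the carboxylate reacts through oxygen so the hindered acyl carbon is never activated and cannot collapse to isocoumarin 8, while the chelated phenol stays protonated and no free base remains to cleave the product.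

Step 9
Reactants: 17 benzyl 2-(benzyloxy)-4-{[2-hydroxy-4-methoxy-6-(2-oxopentyl)benzoyl]oxy}-6-(2-oxopentyl)benzoate
Product: 18 glomellic acid
Conditions: H2 (1 atm), 10% Pd/C, EtOAc, rt, 2 h; filter, crystallise
Reagents that add atoms: none
Why: Neutral heterogeneous hydrogenolysis (O-debenzylation) of the benzyl ester and benzyl ether, which leaves the aryl ester and both ketones intact and avoids the acid or base that would lactonise either keto acid unit.

**Compound list**

1 | trimethylsulfoxonium iodide | C[S+](C)(C)=O.[I-] | starting material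
2 | butanoyl chloride | CCCC(=O)Cl | starting material
3 | dimethylsulfoxonium methylide | [CH2-][S+](C)(C)=O | intermediate
4 | 1-(dimethyl(oxo)-λ6-sulfanylidene)pentan-2-one | CCCC(=O)C=S(C)(C)=O | intermediate
5 | 2,4-dimethoxybenzoic acid | COc1ccc(C(=O)O)c(OC)c1 | starting material
6 | 2,4-dimethoxy-6-(2-oxopentyl)benzoic acid | CCCC(=O)Cc1cc(OC)cc(OC)c1C(=O)O | intermediate
7 | 6,8-dimethoxy-3-propyl-1H-isochromen-1-one | CCCC1=Cc2cc(OC)cc(OC)c2C(=O)O1 | intermediate
8 | 8-hydroxy-6-methoxy-3-propyl-1H-isochromen-1-one | CCCC1=Cc2cc(OC)cc(O)c2C(=O)O1 | intermediate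
9 | dipotassium 4-methoxy-2-oxido-6-(2-oxopentyl)benzoate | CCCC(=O)Cc1cc(OC)cc([O-])c1C(=O)[O-].[K+].[K+] | intermediate
10 | 2-hydroxy-4-methoxy-6-(2-oxopentyl)benzoic acid | CCCC(=O)Cc1cc(OC)cc(O)c1C(=O)O | intermediate
11 | 4-bromo-2-methoxybenzoic acid | COc1cc(Br)ccc1C(=O)O | starting material
12 | 4-bromo-2-methoxy-6-(2-oxopentyl)benzoic acid | CCCC(=O)Cc1cc(Br)cc(OC)c1C(=O)O | intermediate
13 | 6-bromo-8-methoxy-3-propyl-1H-isochromen-1-one | CCCC1=Cc2cc(Br)cc(OC)c2C(=O)O1 | intermediate
14 | 6-bromo-8-hydroxy-3-propyl-1H-isochromen-1-one | CCCC1=Cc2cc(Br)cc(O)c2C(=O)O1 | intermediate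
15 | dipotassium 4-bromo-2-oxido-6-(2-oxopentyl)benzoate | CCCC(=O)Cc1cc(Br)cc([O-])c1C(=O)[O-].[K+].[K+] | intermediate
16 | benzyl 2-(benzyloxy)-4-bromo-6-(2-oxopentyl)benzoate | CCCC(=O)Cc1cc(Br)cc(OCc2ccccc2)c1C(=O)OCc1ccccc1 | intermediate
17 | benzyl 2-(benzyloxy)-4-{[2-hydroxy-4-methoxy-6-(2-oxopentyl)benzoyl]oxy}-6-(2-oxopentyl)benzoate | CCCC(=O)Cc1cc(OC(=O)c2c(O)cc(OC)cc2CC(=O)CCC)cc(OCc2ccccc2)c1C(=O)OCc1ccccc1 | intermediate
18 | glomellic acid, 2-hydroxy-4-{[2-hydroxy-4-methoxy-6-(2-oxopentyl)benzoyl]oxy}-6-(2-oxopentyl)benzoic acid | CCCC(=O)Cc1cc(OC(=O)c2c(O)cc(OC)cc2CC(=O)CCC)cc(O)c1C(=O)O | target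

**Step count and risks**

Total step count: 9. Longest linear sequence: 6 steps (1, 2, 3, 4, 8, 9; the ring B branch 1, 5, 6, 7, 8, 9 is equally long).

Most likely to fail, step 8 (the key C(aryl)–O coupling). It has not been shown on a 2,6-disubstituted salicylic acid carrying a free ketone. Bromide 16 may be reduced, the phenol may be arylated, or traces of base may let the ketone enol of 17 expel the ring B phenoxide and return isocoumarin 8. The fallback reverts to the conventional acyl-transfer polarity. It sets out from 16, which undergoes Miyaura borylation (B2pin2, Pd(dppf)Cl2, KOAc, dioxane, 80 °C) to give benzyl 2-(benzyloxy)-6-(2-oxopentyl)-4-(4,4,5,5-tetramethyl-1,3,2-dioxaborolan-2-yl)benzoate F1. Oxidation with NaBO3·4H2O in THF/H2O at rt gives the phenol benzyl 2-(benzyloxy)-4-hydroxy-6-(2-oxopentyl)benzoate F2. F2 is then esterified with acid 10 using DCC in toluene at 0 °C → rt, through the O-acylisourea of 10 F3, and the sequence comes back to the route at 17. Any 8 formed by competing enol-lactonisation of F3 is recycled through step 4.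

Second, step 2 (C–H acylmethylation/annulation of the electron-rich acid 5). The ylide may instead O-alkylate the carboxylic acid, the acid may protodecarboxylate under the silver/rhodium conditions, and n-alkyl ylides are less proven than aryl ones. The fallback replaces C–H activation by lateral lithiation and sets out from 2. Treatment of 2 with MeNHOMe·HCl and pyridine in CH2Cl2 at 0 °C gives N-methoxy-N-methylbutanamide F4. Commercial methyl 2,4-dimethoxy-6-methylbenzoate F5 is deprotonated with LDA (2.1 equiv, THF, −78 °C) to the benzylic lithium species methyl 2-(lithiomethyl)-4,6-dimethoxybenzoate F6. F6 is acylated by F4 and quenched with aqueous HCl to give methyl 2,4-dimethoxy-6-(2-oxopentyl)benzoate F7. Heating F7 with TsOH·H2O in toluene at reflux closes the enol lactone with loss of methanol, and the sequence comes back to the route at 7.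

Third, step 7 (one-pot opening and double benzylation). With the ketone unmasked, the phenoxide of 15 can act as a base, giving C-benzylation at the doubly activated CH2 or re-closure of the benzyl ester to an isocoumarin. The fallback protects before unmasking and sets out from 14. Benzylation of the ketone-free isocoumarin (BnBr, K2CO3, acetone, reflux) gives 8-(benzyloxy)-6-bromo-3-propyl-1H-isochromen-1-one F8. Saponification with exactly 1.0 equiv KOH in THF/H2O and evaporation gives potassium 2-(benzyloxy)-4-bromo-6-(2-oxopentyl)benzoate F9. This carboxylate monoanion, which contains no phenoxide base, is alkylated with BnBr in DMF at rt, and the sequence comes back to the route at 16.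

**Further compounds**

F1 | step 8 | benzyl 2-(benzyloxy)-6-(2-oxopentyl)-4-(4,4,5,5-tetramethyl-1,3,2-dioxaborolan-2-yl)benzoate | CCCC(=O)Cc1cc(B2OC(C)(C)C(C)(C)O2)cc(OCc2ccccc2)c1C(=O)OCc1ccccc1
F2 | step 8 | benzyl 2-(benzyloxy)-4-hydroxy-6-(2-oxopentyl)benzoate | CCCC(=O)Cc1cc(O)cc(OCc2ccccc2)c1C(=O)OCc1ccccc1
F3 | step 8 | O-acylisourea of 10 (N,N'-dicyclohexylcarbamimidoyl 2-hydroxy-4-methoxy-6-(2-oxopentyl)benzoate) | CCCC(=O)Cc1cc(OC)cc(O)c1C(=O)OC(=NC1CCCCC1)NC1CCCCC1
F4 | step 2 | N-methoxy-N-methylbutanamide | CCCC(=O)N(C)OC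
F5 | step 2 | methyl 2,4-dimethoxy-6-methylbenzoate | COC(=O)c1c(C)cc(OC)cc1OC
F6 | step 2 | methyl 2-(lithiomethyl)-4,6-dimethoxybenzoate | [Li]Cc1cc(OC)cc(OC)c1C(=O)OC
F7 | step 2 | methyl 2,4-dimethoxy-6-(2-oxopentyl)benzoate | CCCC(=O)Cc1cc(OC)cc(OC)c1C(=O)OC
F8 | step 7 | 8-(benzyloxy)-6-bromo-3-propyl-1H-isochromen-1-one | CCCC1=Cc2cc(Br)cc(OCc3ccccc3)c2C(=O)O1
F9 | step 7 | potassium 2-(benzyloxy)-4-bromo-6-(2-oxopentyl)benzoate | CCCC(=O)Cc1cc(Br)cc(OCc2ccccc2)c1C(=O)[O-].[K+]
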